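Remark on the chemistry: the target has no stereocentre, so every chiral intermediate is carried as a racemate or as a mixture of diastereomers; "prenyl" stands for 3-methylbut-2-enyl.

## Analysis of the target

The target (22) is a 2-aryl-1-benzofuran: a furan ring fused to ring A (C3a to C7a) and carrying ring B (C1' to C6') at C2. It has no stereocentre, so the task is one of regiochemistry and of telling the oxygens apart. Five oxygens occur in three states: methyl ethers at C3 and C4', free phenols at C6 and C2', and the ring oxygen O1. Late selective methylation or demethylation is therefore unsafe, and each oxygen should arrive in its final state or under its own mask. The sensitive groups are the C5 prenyl chain and the 3-methoxyfuran. The prenyl chain is a nucleophilic trisubstituted alkene that adds carbenes and protons, is lost on hydrogenation and cyclises onto the C6 hydroxyl to a chroman under acid. The 3-methoxyfuran is an electron-rich enol ether open to oxidation. The difficulty is to build the fully substituted furan with an oxygen at C3 at the correct oxidation level while the ortho-prenylphenol stays intact. The strategy rests on ring B, a 1,3-dioxygenated benzene with OH at C2', OMe at C4' and hydrogen at C3', C5' and C6', joined through C1' to C2, which can be a ketone carbonyl before the furan closes. A 1,1,3-trioxygenated butadiene and a terminal acetylenic ketone give exactly this pattern on cycloaddition and aromatisation, with the two oxygens already differentiated.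

## Retrosynthetic reasoning

22 to 19. The furan is opened at O1–C2. The precursor is α-methoxy ketone 19: C2 is a carbonyl carbon, C3 already bears its methoxy group and one hydrogen, and the future O1 is an acetal-protected phenol on ring A. This cut leaves all C–C bonds of the core to earlier steps and needs no redox change. In the forward direction acid has to unmask both ring A oxygens (20), close the five-membered ring (21) and dehydrate, without touching the prenyl group.

19 to 13 and 16. Ring B is taken apart at C1'–C2' and C5'–C6'. These are the two bonds a [4+2] addition of diene 16 to the alkyne of ynone 13 forms. The cut is placed here because the C2' hydroxyl and the C4' methyl ether then come from different carbons of 16 and never need to be told apart chemically. The aryl ketone that results is also the electrophile required for the furan closure. The forward reaction must be regioselective and must aromatise by expelling one alkoxy group.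

16 to 14. The diene is the O-silylated extended enolate of crotonate 14, one step through dienolate 15.

13 to 10 and 11. The acyl–alkyne bond is cut. Weinreb amide 10 takes up Grignard reagent 11 once only, because chelate 12 holds the tetrahedral stage until work-up.

10 to 8 and 9. The aryl–prenyl bond at C5 is cut to aryl bromide 8 and stannane 9. The coupling is placed after the homologation, so the alkene never meets haloform and base, and before the alkyne is present, so the palladium catalyst meets no terminal acetylene.

8 to 6 to 2. The amide comes from acid 6 through acylimidazole 7. Acid 6 is disconnected at the carboxyl carbon and at the benzylic C–OMe bond: a one-carbon homologation of aldehyde 2 through 3, 4 and 5 installs the carboxyl group and the methoxy group that ends as C3–OMe in one operation.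

2 to 1. Both phenols of 1 are masked as base-stable, acid-labile acetals, which are released in the step where the furan closes.

## Alternatives that were turned down

Alternative 1: The furan is cut at C3–C3a, C3–OMe and O1–C2, giving 4-methoxy-2-(pivaloyloxy)phenylglyoxal A2, 4-prenylresorcinol A3 and the alcoholic solvent as methoxy source. Under mild acid the aldehyde carbon of A2 would alkylate C6 of A3, the benzylic carbinol would ionise to an ortho-quinone methide that the solvent captures, and the neighbouring phenol would condense with the ketone to give the 2'-O-pivalate A1.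
- For: three bonds in one flask and a route of about three steps. On step economy it is clearly stronger than the chosen route.
- Against: A3 is used unprotected under acid, where the prenylphenol can close to a chroman. A3 also offers C2 as a second nucleophilic site. The quinone methide is more likely to be trapped by a second molecule of the electron-rich A3 than by solvent. Arylation at the ketone carbon would give the isomeric 3-aryl series.
- Comparison: the chosen route is longer, but every bond is formed with the regiochemistry fixed by the reagents, and the prenylphenol is exposed to acid only once, in the last step.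

Alternative 2: The dihydrofuran is cut at C2–C3 and O1–C2. The ylide from [4-methoxy-2-(methoxymethoxy)benzyl]dimethylsulfonium bromide A5 would add to 2-hydroxy-4-(methoxymethoxy)-5-prenylbenzaldehyde A6, and the ortho phenoxide would displace the sulfide at the benzylic carbon, giving the trans-dihydrobenzofuranol A4.
- For: the annulation is a well-behaved reaction class, runs under base that the prenyl group tolerates, and is convergent. As a key step it carries less risk than a cycloaddition to a terminal ynone.
- Against: A4 is at the wrong oxidation level. It has to be oxidised to the benzofuran-3(2H)-one A7, whose ambident enolate must then be methylated on oxygen and not at C2. The 3-hydroxybenzofuran tautomer is easily autoxidised. Two stereocentres are made and erased, and both halves need their own syntheses.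
- Comparison: the chosen route brings the C3 methoxy group in with the homologation and needs no redox step and no ambident alkylation. Overall length is similar.

Alternative 3: Ring A is cut at C5–C6. The divinylfuran A9 contains the triene C6=C7–C7a=C3a–C4=C5 and would undergo thermal disrotatory 6π-electrocyclisation, then lose a silanol to give the doubly protected benzofuran A8.
- For: all ring A substituents are fixed by acyclic pieces, and no electrophilic substitution is needed.
- Against: A9 is a tetrasubstituted 3-methoxyfuran with a ketene acetal side chain. It is harder to prepare and more fragile than the target. The cyclisation has to break furan aromaticity at the central double bond, which calls for high temperature.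
- Comparison: it is not stronger on step economy or robustness. Its one advantage, regiochemistry fixed by connectivity, is shared by the chosen route, which builds the simpler ring B from a known diene.

Key step: step 7

## Route

Step 1
Reactants: 1 5-bromo-2,4-dihydroxybenzaldehyde
Product: 2 5-bromo-2,4-bis(methoxymethoxy)benzaldehyde
Conditions: NaH (2.5 equiv), MOMCl (2.5 equiv), DMF, 0 °C → rt
Reagents that add atoms: chloromethyl methyl ether, COCCl
Why: Williamson-type O-alkylation of both phenoxides; NaH breaks the hydrogen bond between the C2 hydroxyl and the aldehyde. The acetals survive KOH, organometallic reagents and palladium catalysis and leave under acid in the last step.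

Step 2
Reactants: 2 5-bromo-2,4-bis(methoxymethoxy)benzaldehyde
Product: 6 racemic 2-[5-bromo-2,4-bis(methoxymethoxy)phenyl]-2-methoxyacetic acid, via tribromomethyl carbinol 3 (not isolated), via gem-dibromo epoxide 4 (not isolated), via acyl bromide 5 (not isolated)
Conditions: CHBr3, KOH, LiCl, MeOH/1,4-dioxane, 0 °C → rt; then cold 1 M aq. HCl to pH 3
Reagents that add atoms: bromoform, BrC(Br)Br; methanol, CO; potassium hydroxide, [K+].[OH-]
Why: Jocic–Reeve homologation: tribromomethanide adds to the aldehyde, alkoxide 3 closes to epoxide 4, methoxide opens it at the benzylic carbon and acyl bromide 5 is hydrolysed to the carboxylate; the new centre is racemic. Aryl bromide and acetals are inert to methanolic KOH. The step is run before prenylation so that no alkene meets dibromocarbene from the haloform.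

Step 3
Reactants: 6 racemic 2-[5-bromo-2,4-bis(methoxymethoxy)phenyl]-2-methoxyacetic acid
Product: 8 racemic 2-[5-bromo-2,4-bis(methoxymethoxy)phenyl]-N,2-dimethoxy-N-methylacetamide, via acylimidazole 7 (not isolated)
Conditions: 1,1'-carbonyldiimidazole, CH2Cl2, rt; then MeNH(OMe)·HCl, rt
Reagents that add atoms: N,O-dimethylhydroxylamine hydrochloride, CNOC.Cl; 1,1'-carbonyldiimidazole, O=C(n1ccnc1)n1ccnc1 (imidazolyl group, in intermediate 7 only)
Why: Amide formation through the acylimidazole under nearly neutral conditions, which the acetals tolerate, gives the Weinreb amide.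

Step 4
Reactants: 8 racemic 2-[5-bromo-2,4-bis(methoxymethoxy)phenyl]-N,2-dimethoxy-N-methylacetamide; 9 tributyl(3-methylbut-2-enyl)stannane
Product: 10 racemic N,2-dimethoxy-N-methyl-2-[2,4-bis(methoxymethoxy)-5-(3-methylbut-2-enyl)phenyl]acetamide
Conditions: Pd(PPh3)4 (cat.), DMF, 95 °C
Reagents that add atoms: none
Why: Stille coupling: zerovalent palladium inserts into the aryl bromide, the prenyl group is transferred from tin, and reductive elimination from the η3-prenyl aryl complex at the less substituted terminus gives the linear prenyl arene. Amide and acetals are inert, and no alkyne is present yet.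

Step 5
Reactants: 10 racemic N,2-dimethoxy-N-methyl-2-[2,4-bis(methoxymethoxy)-5-(3-methylbut-2-enyl)phenyl]acetamide; 11 ethynylmagnesium bromide
Product: 13 racemic 1-methoxy-1-[2,4-bis(methoxymethoxy)-5-(3-methylbut-2-enyl)phenyl]but-3-yn-2-one, via magnesium hemiaminal 12 (not isolated)
Conditions: 11 (3 equiv), THF, −78 → 0 °C; inverse quench into cold 10% aq. citric acid
Reagents that add atoms: none
Why: Weinreb ketone synthesis: chelate 12 prevents a second addition and releases the ynone only on work-up. The inverse acidic quench protonates the liberated hydroxylamine before it can add to the ynone; the weakly basic acetylide does little at the α-CH, whose configuration is irrelevant.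

Step 6
Reactants: 14 methyl (E)-3-methoxybut-2-enoate
Product: 16 (1Z)-1,3-dimethoxy-1-(trimethylsilyloxy)buta-1,3-diene, via lithium dienolate 15 (not isolated)
Conditions: LiN(iPr)2 (commercial solution), THF, −78 °C; then Me3SiCl, −78 °C → rt; non-aqueous work-up, distillation
Reagents that add atoms: chlorotrimethylsilane, C[Si](C)(C)Cl; LiN(iPr)2, CC(C)N([Li])C(C)C (lithium, in intermediate 15 only)
Why: γ-Deprotonation gives the extended enolate, and the hard silyl chloride reacts at oxygen to give the silyl ketene acetal diene. The geometry drawn at C1 is erased later on aromatisation.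

Step 7
Reactants: 13 racemic 1-methoxy-1-[2,4-bis(methoxymethoxy)-5-(3-methylbut-2-enyl)phenyl]but-3-yn-2-one; 16 (1Z)-1,3-dimethoxy-1-(trimethylsilyloxy)buta-1,3-diene
Product: 19 racemic 1-(2-hydroxy-4-methoxyphenyl)-2-methoxy-2-[2,4-bis(methoxymethoxy)-5-(3-methylbut-2-enyl)phenyl]ethanone, via cycloadduct 17 (not isolated), via aryl silyl ether 18 (not isolated)
Conditions: 16 (2.5 equiv), toluene, 20 → 80 °C; then 10% aq. citric acid/THF, rt
Reagents that add atoms: none
Why: Diels–Alder addition of a ketene acetal diene to an acetylenic ketone followed by aromatisation is a known way to chelated 2-hydroxy-4-methoxyaryl ketones. The addition is asynchronous and polarity-matched: the nucleophilic CH2 terminus of 16 bonds to the terminal alkyne carbon (C5'–C6') and the ketene acetal carbon closes onto the acyl-bearing carbon (C1'–C2'), so ring B is closed in one intermolecular [4+2] event. Adduct 17 has a doubly allylic mixed ketal; ionisation there and loss of the C5' proton expel methanol to give silyl ether 18, which the mild acid hydrolyses to the hydrogen-bonded phenol 19. The required regiochemistry, OH ortho and OMe para to the acyl group, is secured by the terminal alkyne, whose unsubstituted carbon is both the more electrophilic and the less hindered. The electron-rich diene should ignore the unactivated prenyl alkene, and the carbonyl group does not react without a Lewis acid. The ketal carbon of 17 is the only new stereocentre; it forms without control and disappears on aromatisation, and the methoxy-bearing carbon stays racemic. The acetals should survive the neutral thermal conditions and the citric acid work-up.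

Step 8
Reactants: 19 racemic 1-(2-hydroxy-4-methoxyphenyl)-2-methoxy-2-[2,4-bis(methoxymethoxy)-5-(3-methylbut-2-enyl)phenyl]ethanone
Product: 22 target, via triphenol ketone 20 (not isolated), via cyclic hemiketal 21 (not isolated)
Conditions: HCl (1.25 M in MeOH), 0 → 40 °C
Reagents that add atoms: none
Why: Acid-catalysed acetal exchange releases both phenols (20); the ring A hydroxyl ortho to the benzylic carbon adds 5-exo-trig to the protonated ketone (21) and dehydration gives the aromatic furan, the usual cyclodehydration of an ortho-hydroxybenzyl aryl ketone. Methanol as solvent makes any ionisation of the benzylic C3–OMe bond degenerate. Dilute acid and low temperature are chosen to spare the prenyl group.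

## Compound list

1 | 5-bromo-2,4-dihydroxybenzaldehyde | O=Cc1cc(Br)c(O)cc1O | starting material
2 | 5-bromo-2,4-bis(methoxymethoxy)benzaldehyde | O=Cc1cc(Br)c(OCOC)cc1OCOC | intermediate
3 | racemic 2,2,2-tribromo-1-[5-bromo-2,4-bis(methoxymethoxy)phenyl]ethanol (formed as its potassium alkoxide) | OC(c1cc(Br)c(OCOC)cc1OCOC)C(Br)(Br)Br | intermediate
4 | racemic 2,2-dibromo-3-[5-bromo-2,4-bis(methoxymethoxy)phenyl]oxirane | BrC1(Br)OC1c1cc(Br)c(OCOC)cc1OCOC | intermediate
5 | racemic 2-[5-bromo-2,4-bis(methoxymethoxy)phenyl]-2-methoxyacetyl bromide | COC(C(=O)Br)c1cc(Br)c(OCOC)cc1OCOC | intermediate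
6 | racemic 2-[5-bromo-2,4-bis(methoxymethoxy)phenyl]-2-methoxyacetic acid | COC(C(=O)O)c1cc(Br)c(OCOC)cc1OCOC | intermediate
7 | racemic 2-[5-bromo-2,4-bis(methoxymethoxy)phenyl]-1-(imidazol-1-yl)-2-methoxyethanone | COC(C(=O)n1ccnc1)c1cc(Br)c(OCOC)cc1OCOC | intermediate
8 | racemic 2-[5-bromo-2,4-bis(methoxymethoxy)phenyl]-N,2-dimethoxy-N-methylacetamide | COC(C(=O)N(C)OC)c1cc(Br)c(OCOC)cc1OCOC | intermediate
9 | tributyl(3-methylbut-2-enyl)stannane | CCCC[Sn](CCCC)(CCCC)CC=C(C)C | starting material
10 | racemic N,2-dimethoxy-N-methyl-2-[2,4-bis(methoxymethoxy)-5-(3-methylbut-2-enyl)phenyl]acetamide | COC(C(=O)N(C)OC)c1cc(CC=C(C)C)c(OCOC)cc1OCOC | intermediate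
11 | ethynylmagnesium bromide | C#C[Mg]Br | starting material
12 | bromomagnesium alkoxide of the hemiaminal from 10 and 11 (diastereomer mixture) | C#CC(O[Mg]Br)(N(C)OC)C(OC)c1cc(CC=C(C)C)c(OCOC)cc1OCOC | intermediate
13 | racemic 1-methoxy-1-[2,4-bis(methoxymethoxy)-5-(3-methylbut-2-enyl)phenyl]but-3-yn-2-one | C#CC(=O)C(OC)c1cc(CC=C(C)C)c(OCOC)cc1OCOC | intermediate
14 | methyl (E)-3-methoxybut-2-enoate | CO/C(C)=C/C(=O)OC | starting material
15 | lithium 1,3-dimethoxybuta-1,3-dien-1-olate (dienolate of 14) | C=C(OC)/C=C(/OC)O[Li] | intermediate
16 | (1Z)-1,3-dimethoxy-1-(trimethylsilyloxy)buta-1,3-diene | C=C(OC)/C=C(/OC)O[Si](C)(C)C | intermediate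
17 | 1-[4,6-dimethoxy-6-(trimethylsilyloxy)cyclohexa-1,4-dien-1-yl]-2-methoxy-2-[2,4-bis(methoxymethoxy)-5-(3-methylbut-2-enyl)phenyl]ethanone (diastereomer mixture) | COC1=CC(OC)(O[Si](C)(C)C)C(C(=O)C(OC)c2cc(CC=C(C)C)c(OCOC)cc2OCOC)=CC1 | intermediate
18 | racemic 2-methoxy-1-[4-methoxy-2-(trimethylsilyloxy)phenyl]-2-[2,4-bis(methoxymethoxy)-5-(3-methylbut-2-enyl)phenyl]ethanone | COc1ccc(C(=O)C(OC)c2cc(CC=C(C)C)c(OCOC)cc2OCOC)c(O[Si](C)(C)C)c1 | intermediate
19 | racemic 1-(2-hydroxy-4-methoxyphenyl)-2-methoxy-2-[2,4-bis(methoxymethoxy)-5-(3-methylbut-2-enyl)phenyl]ethanone | COc1ccc(C(=O)C(OC)c2cc(CC=C(C)C)c(OCOC)cc2OCOC)c(O)c1 | intermediate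
20 | racemic 2-[2,4-dihydroxy-5-(3-methylbut-2-enyl)phenyl]-1-(2-hydroxy-4-methoxyphenyl)-2-methoxyethanone | COc1ccc(C(=O)C(OC)c2cc(CC=C(C)C)c(O)cc2O)c(O)c1 | intermediate
21 | 2-(2-hydroxy-4-methoxyphenyl)-3-methoxy-5-(3-methylbut-2-enyl)-2,3-dihydro-1-benzofuran-2,6-diol (diastereomer mixture) | COc1ccc(C2(O)Oc3cc(O)c(CC=C(C)C)cc3C2OC)c(O)c1 | intermediate
22 | 2-(2-hydroxy-4-methoxyphenyl)-3-methoxy-5-(3-methylbut-2-enyl)-1-benzofuran-6-ol | COc1ccc(-c2oc3cc(O)c(CC=C(C)C)cc3c2OC)c(O)c1 | target

## Step count and least certain steps

Total: 8 steps. Longest linear sequence: 7 steps (1 to 22 through steps 1–5, 7 and 8); the diene branch is one step (step 6).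

Step 7 (key step).
- Risk: the diene may act as a vinylogous Michael donor and stop at an open-chain adduct. The terminal ynone may oligomerise on heating, or its acidic α-CH may protonate and consume the diene. During aromatisation the silyloxy group may be expelled in place of the methoxy group, which would leave the C2' oxygen methylated.
- Fallback: ring B is brought in ready-made by acyl substitution. Commercial 2-bromo-5-methoxyphenol F1 is protected (NaH, MOMCl, DMF) as 1-bromo-4-methoxy-2-(methoxymethoxy)benzene F2. Mg turnings and LiCl in THF convert it into [4-methoxy-2-(methoxymethoxy)phenyl]magnesium bromide F3, which is added to Weinreb amide 10 to give racemic 2-methoxy-1-[4-methoxy-2-(methoxymethoxy)phenyl]-2-[2,4-bis(methoxymethoxy)-5-(3-methylbut-2-enyl)phenyl]ethanone F4. Under the conditions of step 8, F4 loses three acetal groups. The fallback sets out from 10 and returns to the route at 20, which closes to 22.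

Step 8.
- Risk: acid may cyclise the ortho-prenylphenol to a chroman or add methanol across the prenyl alkene. Closure onto the deactivated, hydrogen-bonded ketone may be slow and call for stronger acid. Ionisation at the benzylic C–OMe carbon with capture by the ring B hydroxyl may compete.
- Fallback: prenylation is moved to the end, so the acid step runs on a substrate without an alkene and can be forced. Bromo amide 8 and 11 give racemic 1-[5-bromo-2,4-bis(methoxymethoxy)phenyl]-1-methoxybut-3-yn-2-one F5 (conditions of step 5). Cycloaddition with 16 (conditions of step 7) gives racemic 2-[5-bromo-2,4-bis(methoxymethoxy)phenyl]-1-(2-hydroxy-4-methoxyphenyl)-2-methoxyethanone F6. HCl in MeOH, at reflux if needed, gives 5-bromo-2-(2-hydroxy-4-methoxyphenyl)-3-methoxy-1-benzofuran-6-ol F7. Stille coupling of F7 with 9 (Pd(PPh3)4, DMF, 95 °C) then installs the prenyl group. The fallback sets out from 8 and returns at 22.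

Step 2.
- Risk: addition of tribromomethanide to the electron-rich aldehyde is reversible and may be outrun by Cannizzaro disproportionation or by decomposition of the haloform. An acetal may be lost during acidification.
- Fallback: the C–C bond formation is separated from the substitution. Aldehyde 2 with CHCl3 and DBU (neat, 0 °C → rt) gives the isolable racemic 1-[5-bromo-2,4-bis(methoxymethoxy)phenyl]-2,2,2-trichloroethanol F8. KOH in MeOH then converts F8 through the gem-dichloro epoxide into acid 6. The fallback sets out from 2 and returns at 6.

Step 4.
- Risk: prenyl transfer through the tertiary terminus would give the 1,1-dimethylallyl isomer. Oxidative addition into the electron-rich aryl bromide may be slow, so that protodestannylation takes over.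
- Fallback: the chain is built in two stages. Stille coupling of 8 with allyltributylstannane (Pd(PPh3)4, DMF, 95 °C), where the regiochemistry question does not arise, gives racemic N,2-dimethoxy-N-methyl-2-[2,4-bis(methoxymethoxy)-5-(prop-2-enyl)phenyl]acetamide F9. Cross-metathesis of F9 with 2-methylbut-2-ene (second-generation Grubbs catalyst, CH2Cl2, 40 °C) gives 10. The fallback sets out from 8 and returns at 10.

Step 5.
- Risk: the hydroxylamine released on work-up may add to the ynone in conjugate fashion, and the terminal ynone may decompose under the basic reaction medium.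
- Fallback: the ketone is reached through the alcohol oxidation level. Amide 10 is reduced with iBu2AlH (THF, −78 °C) to racemic 2-methoxy-2-[2,4-bis(methoxymethoxy)-5-(3-methylbut-2-enyl)phenyl]acetaldehyde F10. Addition of 11 gives 1-methoxy-1-[2,4-bis(methoxymethoxy)-5-(3-methylbut-2-enyl)phenyl]but-3-yn-2-ol F11 as a diastereomer mixture. MnO2 (CH2Cl2, rt) oxidises the propargylic alcohol to 13. The fallback sets out from 10 and returns at 13.

## Further compounds

F1 | step 7 | 2-bromo-5-methoxyphenol | COc1ccc(Br)c(O)c1
F2 | step 7 | 1-bromo-4-methoxy-2-(methoxymethoxy)benzene | COCOc1cc(OC)ccc1Br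
F3 | step 7 | [4-methoxy-2-(methoxymethoxy)phenyl]magnesium bromide | COCOc1cc(OC)ccc1[Mg]Br
F4 | step 7 | racemic 2-methoxy-1-[4-methoxy-2-(methoxymethoxy)phenyl]-2-[2,4-bis(methoxymethoxy)-5-(3-methylbut-2-enyl)phenyl]ethanone | COc1ccc(C(=O)C(OC)c2cc(CC=C(C)C)c(OCOC)cc2OCOC)c(OCOC)c1
F5 | step 8 | racemic 1-[5-bromo-2,4-bis(methoxymethoxy)phenyl]-1-methoxybut-3-yn-2-one | C#CC(=O)C(OC)c1cc(Br)c(OCOC)cc1OCOC
F6 | step 8 | racemic 2-[5-bromo-2,4-bis(methoxymethoxy)phenyl]-1-(2-hydroxy-4-methoxyphenyl)-2-methoxyethanone | COc1ccc(C(=O)C(OC)c2cc(Br)c(OCOC)cc2OCOC)c(O)c1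
F7 | step 8 | 5-bromo-2-(2-hydroxy-4-methoxyphenyl)-3-methoxy-1-benzofuran-6-ol | COc1ccc(-c2oc3cc(O)c(Br)cc3c2OC)c(O)c1
F8 | step 2 | racemic 1-[5-bromo-2,4-bis(methoxymethoxy)phenyl]-2,2,2-trichloroethanol | OC(c1cc(Br)c(OCOC)cc1OCOC)C(Cl)(Cl)Cl
F9 | step 4 | racemic N,2-dimethoxy-N-methyl-2-[2,4-bis(methoxymethoxy)-5-(prop-2-enyl)phenyl]acetamide | C=CCc1cc(C(OC)C(=O)N(C)OC)c(OCOC)cc1OCOC
F10 | step 5 | racemic 2-methoxy-2-[2,4-bis(methoxymethoxy)-5-(3-methylbut-2-enyl)phenyl]acetaldehyde | COC(C=O)c1cc(CC=C(C)C)c(OCOC)cc1OCOC
F11 | step 5 | 1-methoxy-1-[2,4-bis(methoxymethoxy)-5-(3-methylbut-2-enyl)phenyl]but-3-yn-2-ol (diastereomer mixture) | C#CC(O)C(OC)c1cc(CC=C(C)C)c(OCOC)cc1OCOC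
A1 | alternative 1 | 2'-O-pivalate of the target | COc1ccc(-c2oc3cc(O)c(CC=C(C)C)cc3c2OC)c(OC(=O)C(C)(C)C)c1
A2 | alternative 1 | 4-methoxy-2-(pivaloyloxy)phenylglyoxal | COc1ccc(C(=O)C=O)c(OC(=O)C(C)(C)C)c1
A3 | alternative 1 | 4-(3-methylbut-2-enyl)benzene-1,3-diol (4-prenylresorcinol) | CC(C)=CCc1ccc(O)cc1O
A4 | alternative 2 | racemic trans-2-[4-methoxy-2-(methoxymethoxy)phenyl]-6-(methoxymethoxy)-5-(3-methylbut-2-enyl)-2,3-dihydro-1-benzofuran-3-ol (one enantiomer drawn) | O[C@H]1[C@H](c2ccc(OC)cc2OCOC)Oc2cc(OCOC)c(CC=C(C)C)cc21
A5 | alternative 2 | [4-methoxy-2-(methoxymethoxy)benzyl]dimethylsulfonium bromide | COc1ccc(C[S+](C)C)c(OCOC)c1.[Br-]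
A6 | alternative 2 | 2-hydroxy-4-(methoxymethoxy)-5-(3-methylbut-2-enyl)benzaldehyde | O=Cc1cc(CC=C(C)C)c(OCOC)cc1O
A7 | alternative 2 | racemic 2-[4-methoxy-2-(methoxymethoxy)phenyl]-6-(methoxymethoxy)-5-(3-methylbut-2-enyl)-1-benzofuran-3(2H)-one | O=C1C(c2ccc(OC)cc2OCOC)Oc2cc(OCOC)c(CC=C(C)C)cc21
A8 | alternative 3 | 6-O-trimethylsilyl 2'-O-methoxymethyl ether of the target | COc1ccc(-c2oc3cc(O[Si](C)(C)C)c(CC=C(C)C)cc3c2OC)c(OCOC)c1
A9 | alternative 3 | 5-[2,2-bis(trimethylsilyloxy)ethenyl]-3-methoxy-2-[4-methoxy-2-(methoxymethoxy)phenyl]-4-[(1E)-5-methylhexa-1,4-dienyl]furan | COc1ccc(-c2oc(C=C(O[Si](C)(C)C)O[Si](C)(C)C)c(/C=C/CC=C(C)C)c2OC)c(OCOC)c1
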